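(All constants come from no measurement; no experiment stands behind them.)

In the closed summer flask, a reading at 5.0 min reports what the enzyme did early, because its first half-life by the pairing step, 2.09 s, is far shorter than the run.

| setting | autumn | summer | midnight | dusk |
|---|---|---|---|---|
| starting material | 0.010 M | 0.010 M | 0.010 M (fed, over 4.00 min) | 0.010 M |
| enzyme | 0.0057 mol% | 0.0057 mol% | 0.0057 mol% | 0.0057 mol% |
| remark | a single well-mixed tank run continuously and read at steady state, 5.0 min in it on average | everything together in a closed stirred flask, run for 5.0 min | a stirred flask in which starting material is dosed at a steady rate over 4.00 min without added volume, worked up at 5.0 min | plug flow through a tube for 5.0 min, no back-mixing |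
| time |  | 5.0 min | 5.0 min | 5.0 min |

    starting material + enzyme → product + enzyme, rate k1*[starting material]^2.5*[enzyme]/(1 + ([starting material]/Kh1)^2.5) (Kh1 = 6.7 mM, k1 = 1.4 × 10⁸ M⁻²·⁵ s⁻¹)
    enzyme → spent catalyst B (k2 = 0.027 s⁻¹)
    2 enzyme → spent catalyst A (k3 = 4.2 × 10⁵ M⁻¹ s⁻¹)

- where a step has two of a species, its rate is k times that concentration squared, and two are used at each turn
- the stated concentrations are those of everything mixed, before any reaction; amounts are the same in each set-up
- the feed brings no volume worth counting
- run time (summer): 5.0 min

- the set-up with the highest amount of product at the outlet or at the end, in percent of the starting material put in ("none" if the first two lie within 2 percentage points) (autumn / summer / midnight / dusk / none)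
- amount of product at the outlet or at the end, in percent of the starting material put in, autumn
- amount of product at the outlet or at the end, in percent of the starting material put in, summer
- amount of product at the outlet or at the end, in percent of the starting material put in, midnight
- amount of product at the outlet or at the end, in percent of the starting material put in, dusk

You have little material, so the next run should go in the set-up that gives most product from one charge. The charge holds 5.70 × 10⁻⁷ M of enzyme. The first-order loss has a half-life of 25.7 s, longer than the pairing step's, so I reckon with both.

The summer flask gets 6.12 s of working time, which is the integral of [enzyme] over the run divided by its charged value. At charged [enzyme] and full [starting material], the rate is 2.14 × 10⁻⁴ M s⁻¹. Multiplied by the working time, that makes 13.1% of the charge. My figure runs high, since the rate drops as [starting material] drops. The dusk tube gives each slice of liquid the same time course as the summer flask.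

The autumn tank is fed continuously. Its balance, counting the enzyme that leaves with the outflow, gives a steady [enzyme] of 3.28 × 10⁻⁸ M, lower than the charge. Its working time is then 17.3 s, longer than the summer flask's by a factor of 2.83. But the tank works at outlet [starting material], and my reckoning stops there. In the midnight flask the dose takes 4.00 min, far longer than the enzyme's first half-life, so I would not dose.

The forecast picks autumn, saying “the well-mixed tank wins by holding enzyme dilute”. It gives 27.9% for the tank, within 26.5% to 29.5%. It gives 12.5% for the summer flask, below my 13.1%, 12.5% for the dusk tube and 0.37% for the midnight flask.

The simulation puts autumn first, with 27.7% at the outlet, against 12.5% for the summer flask, 12.5% for the dusk tube and 0.367% for the midnight flask. So the next run goes in the tank. The autumn tank holds 0.00723 M of starting material throughout. At that concentration and charged [enzyme], the rate is 1.60 × 10⁻⁴ M s⁻¹. Over the tank's working time of 17.3 s, that makes 27.7% of the charge, against the 27.7% read.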